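Slowness is the first thing the alpha run shows, so we begin with its readings.

- alpha: starting material 10 mM; second substrate 10 mM; reagent 15 mM; free catalyst 100 µM; added ligand 99 µM; run made earlier
- flask: starting material 10 mM; second substrate 10.0 mM; reagent 15.0 mM; free catalyst 100 µM; added ligand 66 µM

alpha run (percent of the starting material charged): time / s: target / % = 10.0: 8.0; 20.0: 12.8; 30.0: 16.9; 50.0: 21.5; 80.0: 27.4

(standard deviation of a reading: 0.5 percentage points)

- no earlier run changes the charge of free catalyst; that part of a forecast is a guess
- no earlier run changes the charge of added ligand; that part of a forecast is a guess

* factor on the rate of making target when 50 % of the starting material are converted if free catalyst is charged twice over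
* factor on the rate when 50 % of the starting material are converted if free catalyst is charged at 1000 µM instead

In the first row, target gains 8.0 % in 10.0 s. Between the last two rows it gains 5.9 percentage points in 30.0 s, so the rate read there is lower by a factor of 4.07.

Our own reckoning starts from the charges. We assume that starting material and second substrate each take one reagent, and that second substrate is served in full. The flask holds 15.0 mM of reagent, less than the 20.0 mM that the two would take together, so reagent is the limiting reagent. What remains for starting material is the room, c(reagent) minus c(second substrate), as a share of c(starting material): 50.0 %. The alpha run has the same charges of these three, and its last row stands lower, at 27.4 %.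

The level asked about, 50 %, equals the room. On our assumption the rate asked for therefore lies at the very end of the reagent. We expect that rate to follow both the catalyst and the reagent left at that level, so we place the two factors above the rises in the catalyst charge itself, 2 and 10.0, though we give no figure of our own.

The forecast gives 3.6 (1.8 to 4.2) and 24 (8 to 30), reading the ligand as a tight binder “with only uncomplexed catalyst active”.

The flask gives 13.0 and 702, both above the forecast's ranges.

    reagent + catalyst intermediate A → free catalyst + target (k = 95.0 M⁻¹ s⁻¹)
    second substrate + free catalyst ⇌ catalyst intermediate B (K = 1600 M⁻¹, k = 600 M⁻¹ s⁻¹)
    reagent + catalyst intermediate B → free catalyst + second product (k = 1500 M⁻¹ s⁻¹)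
    starting material + free catalyst ⇌ catalyst intermediate A (K = 220 M⁻¹, k = 23000 M⁻¹ s⁻¹)
    free catalyst + added ligand ⇌ idle complex (K = 1.10 × 10⁶ M⁻¹, k = 650 M⁻¹ s⁻¹)

At 60.0 min the flask holds target at 50.0 % of the starting material charged, with reagent at 0.00753 % of its own charge and second product at 10.0 mM. At 6.00 min it still stands 6 points below the room of 50.0 %, and it reaches the level at 34.3 min, where target is made at 0.00225 mM min⁻¹.

All runs stem from a simulated flask with made-up constants; the scatter is artificial.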